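**Retrosynthetic overview**

1. The last bond made is acyl C2–C3, with the ester C–O bond already in place: terpenyl bromoacetate 14 (C2) is joined to tetraene 21 (C3) in one pot by hydroboration and 1,2-boronate migration. Boron is a traceless linchpin, bonded first to C3, then to C2, then removed.
2. Enabling feature: the ester carbonyl C1 makes C2 an enolisable α-bromo carbon that accepts a group migrating from boron. The saturated C3–C8 run lets C3 be carried as the only vinyl carbon, which 9-BBN distinguishes from the internal Z-olefins C9=C10, C12=C13 and C15=C16.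
3. Tetraene 21 comes from a Z-selective Wittig reaction of the (3Z,6Z)-nonadienyl ylide with hept-6-enal; the other two Z-olefins are bought.
4. Diterpenol 13 comes from C10 + C10 alkylation of (S)-α-cyclogeranyl tolyl sulfone 7 with 8-bromogeranyl acetate 10, then reductive desulfonylation; both E-olefins come from geranyl acetate.
5. Rings: none is formed. The cyclohexene is bought as enone 1; its stereocentre is set as C–O by CBS reduction and relayed to carbon by a suprafacial decarboxylative Claisen rearrangement.

Key step: step 13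

Remark: the ring stereocentre of the target is read from the SMILES as (1S); compounds 1, 3, 8, 15 and 18 are taken as catalogue chemicals.

**Route**

Step 1
Reactants: 1 2,4,4-trimethylcyclohex-2-en-1-one
Product: 2 (1R)-2,4,4-trimethylcyclohex-2-en-1-ol
Conditions: (S)-Me-CBS (10 mol%), BH3·SMe2 (0.7 equiv), THF, −20 °C; MeOH quench
Reagents that add atoms: none
Why: Corey–Bakshi–Shibata reduction, in which the ketone binds the (S)-oxazaborolidine–borane complex with the larger methyl-substituted vinyl arm turned away from the catalyst, so hydride should reach the face that gives the (R)-carbinol by 1,2-reduction without touching the C=C bond.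

Step 2
Reactants: 2 (1R)-2,4,4-trimethylcyclohex-2-en-1-ol; 3 2-[(4-methylphenyl)sulfonyl]acetic acid
Product: 4 (1R)-2,4,4-trimethylcyclohex-2-en-1-yl 2-[(4-methylphenyl)sulfonyl]acetate
Conditions: DIC (1.2 equiv), DMAP (5 mol%), CH2Cl2, 0 °C → rt
Reagents that add atoms: none
Why: Carbodiimide (Steglich-type) esterification acylates the secondary allylic alcohol at oxygen, so the (R) C–O stereocentre is carried over unchanged.

Step 3
Reactants: 4 (1R)-2,4,4-trimethylcyclohex-2-en-1-yl 2-[(4-methylphenyl)sulfonyl]acetate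
Product: 7 1-methyl-4-({[(1S)-2,6,6-trimethylcyclohex-2-en-1-yl]methyl}sulfonyl)benzene, via ketene silyl acetal 5 (not isolated), via silyl ester 6 (not isolated)
Conditions: BSA (0.2 equiv), KOAc (10 mol%), toluene, 110 °C, sealed tube
Reagents that add atoms: none
Why: Decarboxylative Claisen rearrangement of an allylic sulfonylacetate, in which the [3,3] shift of the ketene silyl acetal is suprafacial across the ring so the new C–C bond forms at the former C3 on the face that carried the C–O bond ((R) C–O becomes (S) C–C), and acetate-induced desilylation and loss of CO2 from the α-sulfonyl silyl ester leave the homoallylic sulfone.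

Step 4
Reactants: 8 geranyl acetate
Product: 9 (2E,6E)-8-hydroxy-3,7-dimethylocta-2,6-dien-1-yl acetate
Conditions: SeO2 (10 mol%), t-BuOOH (70% aq., 2.5 equiv), salicylic acid (10 mol%), CH2Cl2, rt
Reagents that add atoms: tert-butyl hydroperoxide CC(C)(C)OO
Why: Sharpless-modified Riley allylic oxidation (ene reaction, then [2,3] shift) attacks the more electron-rich 6,7-olefin remote from the acetate at its (E)-methyl group and should give the (E)-configured primary allylic alcohol.

Step 5
Reactants: 9 (2E,6E)-8-hydroxy-3,7-dimethylocta-2,6-dien-1-yl acetate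
Product: 10 (2E,6E)-8-bromo-3,7-dimethylocta-2,6-dien-1-yl acetate
Conditions: CBr4 (1.2 equiv), PPh3 (1.25 equiv), CH2Cl2, 0 °C
Reagents that add atoms: carbon tetrabromide BrC(Br)(Br)Br
Why: Appel bromination of a primary allylic alcohol proceeds by SN2 at carbon under neutral conditions and keeps the acetate and both E-olefins.

Step 6
Reactants: 7 1-methyl-4-({[(1S)-2,6,6-trimethylcyclohex-2-en-1-yl]methyl}sulfonyl)benzene; 10 (2E,6E)-8-bromo-3,7-dimethylocta-2,6-dien-1-yl acetate
Product: 12 (2E,6E)-3,7-dimethyl-9-[(4-methylphenyl)sulfonyl]-9-[(1S)-2,6,6-trimethylcyclohex-2-en-1-yl]nona-2,6-dien-1-yl acetate (both C9 epimers), via lithiated sulfone 11 (not isolated)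
Conditions: n-BuLi (1.05 equiv), THF, −78 °C, 30 min; then 10, −78 → −40 °C
Reagents that add atoms: none
Why: Julia-type sulfone alkylation, in which the soft α-sulfonyl carbanion should displace the primary allylic bromide by SN2 faster than it adds to the acetate at −78 °C; the ring C–H is not acidic, so the stereocentre is untouched, and the new sulfonyl-bearing centre is erased in step 7.

Step 7
Reactants: 12 (2E,6E)-3,7-dimethyl-9-[(4-methylphenyl)sulfonyl]-9-[(1S)-2,6,6-trimethylcyclohex-2-en-1-yl]nona-2,6-dien-1-yl acetate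
Product: 13 (2E,6E)-3,7-dimethyl-9-[(1S)-2,6,6-trimethylcyclohex-2-en-1-yl]nona-2,6-dien-1-ol
Conditions: Mg turnings (10 equiv), HgCl2 (2 mol%), MeOH–THF 3:1, rt → 45 °C; aq NH4Cl
Reagents that add atoms: none
Why: Dissolving-metal reductive desulfonylation (Mg/MeOH) cleaves the non-allylic C–SO2Ar bond by electron transfer and protonation while the magnesium methoxide formed transesterifies the acetate; isolated olefins and the remote stereocentre are inert to these conditions.

Step 8
Reactants: 13 (2E,6E)-3,7-dimethyl-9-[(1S)-2,6,6-trimethylcyclohex-2-en-1-yl]nona-2,6-dien-1-ol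
Product: 14 (2E,6E)-3,7-dimethyl-9-[(1S)-2,6,6-trimethylcyclohex-2-en-1-yl]nona-2,6-dien-1-yl 2-bromoacetate
Conditions: BrCH2COBr (1.2 equiv), pyridine (1.5 equiv), CH2Cl2, −20 → 0 °C
Reagents that add atoms: bromoacetyl bromide BrCC(Br)=O
Why: Acylation of the primary allylic alcohol by the acid bromide (nucleophilic acyl substitution) is fast at low temperature and the buffered medium should prevent allylic displacement.

Step 9
Reactants: 15 (3Z,6Z)-nona-3,6-dien-1-ol
Product: 16 (3Z,6Z)-1-iodonona-3,6-diene
Conditions: I2 (1.2 equiv), PPh3 (1.2 equiv), imidazole (1.5 equiv), CH2Cl2, 0 °C, dark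
Reagents that add atoms: iodine II
Why: Appel-type iodination (Garegg–Samuelsson conditions) converts the primary homoallylic alcohol by SN2 without touching the skipped Z,Z-diene.

Step 10
Reactants: 16 (3Z,6Z)-1-iodonona-3,6-diene
Product: 17 [(3Z,6Z)-nona-3,6-dien-1-yl]triphenylphosphonium iodide
Conditions: PPh3 (1.1 equiv), MeCN, 80 °C, dark, argon
Reagents that add atoms: triphenylphosphine c1ccc(cc1)P(c1ccccc1)c1ccccc1
Why: SN2 quaternisation of triphenylphosphine by a primary iodide under neutral conditions should give the phosphonium salt and leave the skipped diene unconjugated.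

Step 11
Reactants: 18 hept-6-en-1-ol
Product: 19 hept-6-enal
Conditions: TEMPO (10 mol%), PhI(OAc)2 (1.1 equiv), CH2Cl2, rt
Reagents that add atoms: none
Why: Oxoammonium (TEMPO/PhI(OAc)2) oxidation of a primary alcohol stops at the aldehyde and does not touch the terminal olefin.

Step 12
Reactants: 17 [(3Z,6Z)-nona-3,6-dien-1-yl]triphenylphosphonium iodide; 19 hept-6-enal
Product: 21 (7Z,10Z,13Z)-hexadeca-1,7,10,13-tetraene, via phosphorus ylide 20 (not isolated)
Conditions: NaHMDS (1.0 equiv), THF, −78 °C; then 19, −78 °C → rt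
Reagents that add atoms: none
Why: Wittig olefination with a non-stabilised ylide under lithium-free conditions is kinetically controlled through the cis-oxaphosphetane and should give the new 7,8-olefin with Z geometry, as is usual for homoallylic ylides in skipped-polyene synthesis.

Step 13
Reactants: 21 (7Z,10Z,13Z)-hexadeca-1,7,10,13-tetraene; 14 (2E,6E)-3,7-dimethyl-9-[(1S)-2,6,6-trimethylcyclohex-2-en-1-yl]nona-2,6-dien-1-yl 2-bromoacetate
Product: 24 (2E,6E)-3,7-dimethyl-9-[(1S)-2,6,6-trimethylcyclohex-2-en-1-yl]nona-2,6-dien-1-yl (9Z,12Z,15Z)-octadeca-9,12,15-trienoate (CNP0115076.1), via B-alkyl-9-BBN 22 (not isolated), via α-boryl ester 23 (not isolated)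
Conditions: 21 (1.2 equiv), 9-BBN-H (0.5 M in THF, 1.15 equiv), 0 °C → rt, 3 h; then 14 (1.0 equiv), 0 °C; pre-formed potassium 2,6-di-tert-butylphenoxide (1.0 M in THF, 1.1 equiv) added dropwise, 0 °C → rt; aq NH4Cl
Reagents that add atoms: none
Why: 9-BBN adds anti-Markovnikov to the single monosubstituted olefin of 21 and places boron on C3; the hindered phenoxide then deprotonates bromoacetate 14 at C2, the bromo-enolate binds boron to give a borate, and 1,2-migration of the primary C3 alkyl group from boron to C2 with loss of bromide forms the C2–C3 bond, after which the α-boryl ester (boron enolate) 23 is protonolysed by the liberated phenol. The closest known reaction type is the Brown α-alkylation of α-bromo esters with B-alkyl-9-BBN derivatives under potassium 2,6-di-tert-butylphenoxide, a transition-metal-free 1,2-metallate rearrangement. No ring is closed and no stereocentre is created; boron is bonded first to C3, then to C2, and is finally removed. The hydroboration must select one of four olefins, which is secured by the terminal position of C3 and the four-methylene spacer to C9=C10, because 9-BBN is expected to react with a vinyl group at least two orders of magnitude faster than with cis-1,2-disubstituted olefins, and no B–H remains when the trisubstituted olefins of 14 are introduced. Migration of the primary alkyl group and not of a ring B–C bond is secured by the 9-BBN framework, whose bicyclic bonds are reluctant to migrate in this reaction. The weak, non-nucleophilic base at 0 °C should leave the bis-allylic positions, the allylic ester and the ring stereocentre untouched, and rapid protonolysis of the boron enolate should forestall an Ireland–Claisen-type shift through the allylic ester.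

**Compound list**

1 | 2,4,4-trimethylcyclohex-2-en-1-one | O=C1CCC(C)(C)C=C1C | starting material
2 | (1R)-2,4,4-trimethylcyclohex-2-en-1-ol | O[C@H]1C(C)=CC(C)(C)CC1 | intermediate
3 | 2-[(4-methylphenyl)sulfonyl]acetic acid (tosylacetic acid) | Cc1ccc(cc1)S(=O)(=O)CC(=O)O | starting material
4 | (1R)-2,4,4-trimethylcyclohex-2-en-1-yl 2-[(4-methylphenyl)sulfonyl]acetate | Cc1ccc(cc1)S(=O)(=O)CC(=O)O[C@H]1C(C)=CC(C)(C)CC1 | intermediate
5 | O-trimethylsilyl ketene acetal of 4 (olefin geometry not defined) | Cc1ccc(cc1)S(=O)(=O)C=C(O[Si](C)(C)C)O[C@H]1C(C)=CC(C)(C)CC1 | intermediate (not isolated)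
6 | trimethylsilyl 2-[(4-methylphenyl)sulfonyl]-2-[(1S)-2,6,6-trimethylcyclohex-2-en-1-yl]acetate (epimers at C2) | Cc1ccc(cc1)S(=O)(=O)C(C(=O)O[Si](C)(C)C)[C@@H]1C(C)=CCCC1(C)C | intermediate (not isolated)
7 | 1-methyl-4-({[(1S)-2,6,6-trimethylcyclohex-2-en-1-yl]methyl}sulfonyl)benzene ((S)-α-cyclogeranyl p-tolyl sulfone) | Cc1ccc(cc1)S(=O)(=O)C[C@@H]1C(C)=CCCC1(C)C | intermediate
8 | geranyl acetate, (2E)-3,7-dimethylocta-2,6-dien-1-yl acetate | CC(=O)OC/C=C(\C)CCC=C(C)C | starting material
9 | (2E,6E)-8-hydroxy-3,7-dimethylocta-2,6-dien-1-yl acetate | CC(=O)OC/C=C(\C)CC/C=C(\C)CO | intermediate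
10 | (2E,6E)-8-bromo-3,7-dimethylocta-2,6-dien-1-yl acetate | CC(=O)OC/C=C(\C)CC/C=C(\C)CBr | intermediate
11 | α-lithio derivative of sulfone 7 | Cc1ccc(cc1)S(=O)(=O)C([Li])[C@@H]1C(C)=CCCC1(C)C | intermediate (not isolated)
12 | (2E,6E)-3,7-dimethyl-9-[(4-methylphenyl)sulfonyl]-9-[(1S)-2,6,6-trimethylcyclohex-2-en-1-yl]nona-2,6-dien-1-yl acetate (both C9 epimers) | CC(=O)OC/C=C(\C)CC/C=C(\C)CC(S(=O)(=O)c1ccc(C)cc1)[C@@H]1C(C)=CCCC1(C)C | intermediate
13 | (2E,6E)-3,7-dimethyl-9-[(1S)-2,6,6-trimethylcyclohex-2-en-1-yl]nona-2,6-dien-1-ol | OC/C=C(\C)CC/C=C(\C)CC[C@@H]1C(C)=CCCC1(C)C | intermediate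
14 | (2E,6E)-3,7-dimethyl-9-[(1S)-2,6,6-trimethylcyclohex-2-en-1-yl]nona-2,6-dien-1-yl 2-bromoacetate | BrCC(=O)OC/C=C(\C)CC/C=C(\C)CC[C@@H]1C(C)=CCCC1(C)C | intermediate
15 | (3Z,6Z)-nona-3,6-dien-1-ol | CC/C=C\C/C=C\CCO | starting material
16 | (3Z,6Z)-1-iodonona-3,6-diene | CC/C=C\C/C=C\CCI | intermediate
17 | [(3Z,6Z)-nona-3,6-dien-1-yl]triphenylphosphonium iodide | CC/C=C\C/C=C\CC[P+](c1ccccc1)(c1ccccc1)c1ccccc1.[I-] | intermediate
18 | hept-6-en-1-ol | C=CCCCCCO | starting material
19 | hept-6-enal | C=CCCCCC=O | intermediate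
20 | [(3Z,6Z)-nona-3,6-dien-1-ylidene]triphenylphosphorane | CC/C=C\C/C=C\CC=P(c1ccccc1)(c1ccccc1)c1ccccc1 | intermediate (not isolated)
21 | (7Z,10Z,13Z)-hexadeca-1,7,10,13-tetraene | CC/C=C\C/C=C\C/C=C\CCCCC=C | intermediate
22 | 9-[(7Z,10Z,13Z)-hexadeca-7,10,13-trien-1-yl]-9-borabicyclo[3.3.1]nonane | CC/C=C\C/C=C\C/C=C\CCCCCCB1C2CCCC1CCC2 | intermediate (not isolated)
23 | (2E,6E)-3,7-dimethyl-9-[(1S)-2,6,6-trimethylcyclohex-2-en-1-yl]nona-2,6-dien-1-yl (9Z,12Z,15Z)-2-(9-borabicyclo[3.3.1]nonan-9-yl)octadeca-9,12,15-trienoate (C-bound form of the boron enolate; C2 not defined) | CC/C=C\C/C=C\C/C=C\CCCCCCC(B1C2CCCC1CCC2)C(=O)OC/C=C(\C)CC/C=C(\C)CC[C@@H]1C(C)=CCCC1(C)C | intermediate (not isolated)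
24 | (2E,6E)-3,7-dimethyl-9-[(1S)-2,6,6-trimethylcyclohex-2-en-1-yl]nona-2,6-dien-1-yl (9Z,12Z,15Z)-octadeca-9,12,15-trienoate (CNP0115076.1) | CC/C=C\C/C=C\C/C=C\CCCCCCCC(=O)OC/C=C(\C)CC/C=C(\C)CC[C@@H]1C(C)=CCCC1(C)C | target

**Step count and risks**

Total step count: 13. Longest linear sequence: 7 steps (1, 2, 3, 6, 7, 8, 13).

Steps most likely to fail:

Step 3. The [3,3] shift must form a bond at the ring carbon next to the gem-dimethyl group and may be slow, so that thermal ionisation of the allylic C–O bond (elimination, or ion-pair return with loss of enantiopurity) could overtake rearrangement. The fallback sets out from alcohol 2 and replaces the thermal ester rearrangement by an anionic [2,3] shift at −78 °C. Alkylation of 2 with KH and Bu3SnCH2I in THF should give tributyl({[(1R)-2,4,4-trimethylcyclohex-2-en-1-yl]oxy}methyl)stannane F1. Tin–lithium exchange with n-BuLi at −78 °C should trigger a Wittig–Still rearrangement, again suprafacial, to [(1S)-2,6,6-trimethylcyclohex-2-en-1-yl]methanol F2. Hata thioetherification with di-p-tolyl disulfide and PBu3 should then give 1-methyl-4-({[(1S)-2,6,6-trimethylcyclohex-2-en-1-yl]methyl}sulfanyl)benzene F3. Molybdate-catalysed H2O2 oxidation at sulfur returns to the route at sulfone 7.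

Step 13. The bromoacetate enolate may condense with itself (Darzens- or Claisen-type) faster than the hindered borane captures it, or the boron enolate may undergo a [3,3] shift through the allylic ester before protonolysis. The fallback sets out from tetraene 21 and diterpenol 13 and makes the same C2–C3 connection as an olefin. Hydroboration of 21 with 9-BBN followed by NaBO3 oxidation should give (7Z,10Z,13Z)-hexadeca-7,10,13-trien-1-ol F4, and Dess–Martin oxidation (NaHCO3 buffer) should give (7Z,10Z,13Z)-hexadeca-7,10,13-trienal F5. Esterification of 13 with diethylphosphonoacetic acid (DIC, DMAP) should give (2E,6E)-3,7-dimethyl-9-[(1S)-2,6,6-trimethylcyclohex-2-en-1-yl]nona-2,6-dien-1-yl 2-(diethoxyphosphoryl)acetate F6. Masamune–Roush Horner–Wadsworth–Emmons olefination of F5 with F6 (LiCl, DBU, MeCN) should give (2E,6E)-3,7-dimethyl-9-[(1S)-2,6,6-trimethylcyclohex-2-en-1-yl]nona-2,6-dien-1-yl (2E,9Z,12Z,15Z)-octadeca-2,9,12,15-tetraenoate F7. Copper hydride conjugate reduction (Stryker's reagent with a silane, toluene) should saturate only the conjugated 2,3-olefin and return to the route at target 24.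

Step 1. Facial discrimination in hydride delivery may be insufficient, because the two carbonyl flanks (a methyl-bearing sp2 carbon and a CH2) differ only moderately in size, and any deficit in enantiopurity would be carried to the target. The fallback sets out from enone 1 and replaces asymmetric reduction by enzymatic kinetic resolution. Luche reduction (NaBH4, CeCl3, MeOH) should give racemic 2,4,4-trimethylcyclohex-2-en-1-ol F8. Lipase-catalysed acylation (immobilised Candida antarctica lipase B, vinyl acetate, MTBE), run to about half conversion, is expected by Kazlauskas' rule to acylate the (R)-enantiomer and give (1R)-2,4,4-trimethylcyclohex-2-en-1-yl acetate F9, which is separated from the unreacted (S)-alcohol. Methanolysis of F9 (K2CO3, MeOH) returns to the route at alcohol 2.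

Further compounds
F1 | step 3 | tributyl({[(1R)-2,4,4-trimethylcyclohex-2-en-1-yl]oxy}methyl)stannane | CCCC[Sn](CCCC)(CCCC)CO[C@H]1C(C)=CC(C)(C)CC1
F2 | step 3 | [(1S)-2,6,6-trimethylcyclohex-2-en-1-yl]methanol | OC[C@@H]1C(C)=CCCC1(C)C
F3 | step 3 | 1-methyl-4-({[(1S)-2,6,6-trimethylcyclohex-2-en-1-yl]methyl}sulfanyl)benzene | Cc1ccc(cc1)SC[C@@H]1C(C)=CCCC1(C)C
F4 | step 13 | (7Z,10Z,13Z)-hexadeca-7,10,13-trien-1-ol | CC/C=C\C/C=C\C/C=C\CCCCCCO
F5 | step 13 | (7Z,10Z,13Z)-hexadeca-7,10,13-trienal | CC/C=C\C/C=C\C/C=C\CCCCCC=O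
F6 | step 13 | (2E,6E)-3,7-dimethyl-9-[(1S)-2,6,6-trimethylcyclohex-2-en-1-yl]nona-2,6-dien-1-yl 2-(diethoxyphosphoryl)acetate | CCOP(=O)(OCC)CC(=O)OC/C=C(\C)CC/C=C(\C)CC[C@@H]1C(C)=CCCC1(C)C
F7 | step 13 | (2E,6E)-3,7-dimethyl-9-[(1S)-2,6,6-trimethylcyclohex-2-en-1-yl]nona-2,6-dien-1-yl (2E,9Z,12Z,15Z)-octadeca-2,9,12,15-tetraenoate | CC/C=C\C/C=C\C/C=C\CCCCC/C=C/C(=O)OC/C=C(\C)CC/C=C(\C)CC[C@@H]1C(C)=CCCC1(C)C
F8 | step 1 | racemic 2,4,4-trimethylcyclohex-2-en-1-ol | CC1=CC(C)(C)CCC1O
F9 | step 1 | (1R)-2,4,4-trimethylcyclohex-2-en-1-yl acetate | CC(=O)O[C@H]1C(C)=CC(C)(C)CC1
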